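## Structural features

α-Onocerin is a C2-symmetric C30 diol in which two identical trans-decalins, rings A/B (C1–C10) and rings D/E (C13–C22), are held together only by the C11–C12 ethano bridge between C9 and C13. Each half carries four stereocentres: the contiguous set C5–C10–C9 (C17–C18–C13), with H5 trans to the angular methyl on C10 and the C9–C11 bond cis to it, and the equatorial carbinol C3 (C21), which the gem-dimethyl carbon C4 (C22) separates from C5 (C17). The quaternary carbons C10 and C18 stand directly next to the bridge-bearing methines C9 and C13, so the most congested bonds lie where the halves meet. The fragile groups are the exocyclic 1,1-disubstituted alkenes C8=C26 and C14=C27, which acid can shift into the rings or draw into cation–olefin cyclisation across the bridge; they are best made last, from ketones, whereas the neopentyl-type secondary alcohols are robust. The real difficulty is to set C9/C10 and C13/C18 with the same absolute sense in both halves (C2, not meso) without running a long sequence twice. The key step uses the position of C10 (C18) in ring B (ring D) between C9 (C13) and C5 (C17): with ketone carbons at C5 and C17 and the methyl groups already on C10 and C18, rings A and E can be annulated last and in both directions at once, each new quaternary centre being steered by its neighbour C9 or C13.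

## Logic of the disconnections

15 to 14: the bonds C8=C26 and C14=C27 are cut. These acid-labile alkenes are the only sensitive function, and the ketones left behind are stable and mark where C8 and C14 must be oxygenated. Two carbons and the fragile groups disappear. The forward step must methylenate two hindered, enolisable ketones in the presence of free hydroxyl groups; base is tolerable because C9 and C13 already hold their thermodynamically preferred configuration.

14 to 12 (through 13): no skeletal bond is cut. The C3–H and C21–H bonds are retraced to ketones and the C8/C14 carbonyls to dioxolanes, which keeps the two kinds of carbonyl distinguishable. The C3 and C21 stereocentres vanish. The forward step needs axial hydride delivery at C3 and C21 and acetal hydrolysis only after the hydride has been destroyed.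

12 to 10 (through 11): one C4–CH3 and one C22–CH3 bond are cut, together with the C5–H and C17–H bonds. The 4-methyl enone is the direct outcome of an annulation and, on reduction, the source of a regiodefined enolate. Two carbons and the C5/C17 stereocentres are removed. The forward step must protonate C5 and C17 trans to the angular methyls and alkylate only at C4 and C22, twice in one molecule.

10 to 7 and two molecules of 8 (through 9): the bonds C1–C10 and C4=C5, and C18–C19 and C17=C22, are cut. Rings A and E fall away as two five-carbon enones, and the tetracycle shrinks to a bis-cyclohexanone whose only controlling stereocentres are C9 and C13. The forward step must place the Michael addition at the more substituted α-carbon (C10, C18) and on the face anti to the bridge, independently in both rings, and it must consume one molecule of 8 per ring.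

7 to 6 to 4 (through 5): going from 7 to 6 cuts no skeletal bond but restores C6=C7, C15=C16 and C11=C12; going from 6 to 4 cuts the C10–CH3 and C18–CH3 bonds. With the ring unsaturation pointing at the quaternary ketal carbons, C10 and C18 are the only enolisable positions, so the methyl groups go in regiospecifically and no conjugate addition to an α-substituted enone is needed. The forward steps need a clean twofold kinetic enolate methylation and a hydrogenation that leaves the allylic centres C9 and C13 untouched.

4 to two molecules of 1 and 2 (through 3): the bonds C9–C11 and C12–C13 are cut. The bridge is a two-carbon unit that can act twice as a nucleophile, and since C9 and C13 are identical, one chiral catalyst can set both. The skeleton reduces to an achiral dienone and a linchpin. The forward step needs two enantioselective conjugate additions of the same sense, one per ring and no more.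

## Other disconnections considered

Alternative 1: The cut passes through rings B and D at C5–C10 and C8–C9 (C17–C18 and C13–C14), leading from the bis-decalin 11,12-dione A1 back to the open-chain bis-trienyl 1,2-dione A2. In the forward sense, heating A2 (if needed with Me2AlCl) would let each (E)-enone C9=C10 (C13=C18) add to its own tethered 8-silyloxy diene and close all four rings at once.
- In favour: the dienophile geometry fixes the cis relation of the angular methyl and the bridge stereospecifically, and the gem-dimethyl groups, the C3/C21 oxygens and the C8/C14 oxygens are already present. In rings and stereocentres formed per operation this alternative is the better of the two, and it needs no reductive methylation.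
- Against: the dienophile is β,β-disubstituted and conjugated to a 1,2-dione, so it should be sluggish thermally, while Lewis acids endanger the silyl dienol ethers and the MOM groups. The trans ring fusion depends on one folding of the tether, guided only by C3 (C21) across the gem-dimethyl carbon, and two independent cycloadditions must both fold correctly. A2 is a long polyene with four defined alkene geometries and a reactive ene-dione core. After the cycloaddition the C11 and C12 carbonyls are surplus and would have to be removed next to C9 and C13, in addition to hydrogenation of C6=C7 and C15=C16, oxidation at C8/C14, methylenation and MOM cleavage.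
- Comparison: structurally, A1 carries more of the final substitution than 10 but also oxygen at the wrong carbons, whereas 10 lacks only two methyl groups and two hydrogens. Mechanistically, a concerted cycloaddition is at least the equal of the stepwise Michael–aldol sequence for the methyl/bridge relationship, but weaker for the ring fusion, which the chosen plan sets separately. In step economy the chosen plan (seven steps) is expected to be clearly shorter, since both the preparation of A2 and the clean-up after A1 are multi-step.

Alternative 2: The cut is made at C9–C10 and C13–C18, leading from the diacid A3 back to the (E)-hex-3-enedioate diester A4 of two ring A cyclohexenols. In the forward sense, double enolisation and silylation of A4 (KN(SiMe3)2, Me3SiCl) and warming would trigger two [3,3] shifts that move chirality from the C2 and C20 carbinols to C10 and C18.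
- In favour: the most congested bonds of the molecule would be made by an intramolecular pericyclic process, the linchpin is simple, and the absolute configuration comes from an enantiopure alcohol, not from a catalyst that has to act twice. On the C2-versus-meso question the alternative is therefore the equal of the chosen plan, or better.
- Against: no ring is closed. Rings B and D would still have to be built from the C8/C14 acids and the C6/C16 silyloxymethyl groups, with C7 and C15 still missing. The α-carbons of A4 are also allylic, so extended enolates, double-bond migration into conjugation and loss of ketene acetal geometry (which decides C9 and C13) are real concerns, as is a competing boat transition state. Each ring A unit needs three stereocentres before the key step, and A3 carries surplus unsaturation (C1=C2, C19=C20, C11=C12) and the wrong oxidation level at C8 and C14.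
- Comparison: structurally, A3 is further from the target than 10, with two rings missing against none. Mechanistically, the sigmatropic transfer is more strictly stereospecific than a substrate-controlled Michael addition, which is a point in its favour. In step economy it should be much the longer route.

Alternative 3: Only ring B is cut, at C7–C8 and C9–C10, leading from the coupled product A5 back to the ring A silyloxy diene A6 and the allenyl ketone A7, which carries the finished D/E half. In the forward sense, a Lewis-acid Diels–Alder reaction between A6 and the α,β-bond of A7 would close ring B.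
- In favour: the C8 methylene arrives with the allene, so no late methylenation of a hindered ketone is needed; on this point the alternative is the better of the two. The regiochemistry is electronically matched (silyloxy at C6 para to the acyl group at C9), and the coupling is convergent.
- Against: the plan is not two-directional. One half must be complete before the other is started, so the symmetry is unused and two different sequences are needed. The diene terminus C10 is fully substituted, which should slow the cycloaddition, while allenyl ketones are prone to isomerise or oligomerise under Lewis acids. Facial selectivity would depend on remote C3 and on the chiral dienophile, with matched or mismatched pairing unknown in advance, and endo/exo selection decides C9. Afterwards the C6 oxygen and the C11 ketone must both be removed and H5 set, all in the presence of two acid-sensitive methylenes.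
- Comparison: structurally, A5 is closer to the target than 10 in carbon count but has oxygen at C6 and C11 to remove. Mechanistically, the cycloaddition forms the quaternary centre in one concerted event, comparable to the chosen plan, but with less certain face control. In step economy the chosen plan is expected to be clearly shorter because it makes both halves at once.

Key step: step 4

Assumption: the sense of induction of the rhodium/diene catalyst with dienone 1 is taken to parallel that with cyclohex-2-enone; if it proves opposite, the antipodal ligand is used.

## Route

Step 1
Reactants: 1 1,4-dioxaspiro[4.5]deca-6,9-dien-8-one (p-benzoquinone mono(ethylene ketal): two molecules are incorporated); 2 (E)-1,2-bis(4,4,5,5-tetramethyl-1,3,2-dioxaborolan-2-yl)ethene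
Product: 4 (E)-1,2-bis[(6S)-8-oxo-1,4-dioxaspiro[4.5]dec-9-en-6-yl]ethene, via mono-adduct alkenylboronate 3 (not isolated)
Conditions: 1 (2.6 equiv), [RhCl(C2H4)2]2 (3 mol %), (S,S)-Ph-bod* [(1S,4S)-2,5-diphenylbicyclo[2.2.2]octa-2,5-diene, 6.6 mol %], KOH (0.3 equiv), dioxane/H2O 10:1, 40 °C
Reagents that add atoms: p-benzoquinone mono(ethylene ketal) (second molecule of 1), O=C1C=CC2(OCCO2)C=C1
Why: Hayashi–Miyaura rhodium-catalysed asymmetric conjugate addition: each C–B bond transmetalates to the hydroxorhodium–diene complex, the alkenylrhodium inserts a dienone C=C at the carbon next to the ketal and water protonates the oxa-π-allyl complex, so that mono-adduct 3, itself an (E)-alkenylboronate, re-enters the cycle and takes up a second molecule of 1. Both C9 and C13 are set by the ligand in the same sense (catalyst control), which should make the C2 isomer dominant and turn a rare mismatched addition into the separable meso diastereomer; the (E) geometry is retained. The excess of the more reactive dienone 1 keeps the alkenylrhodium away from the hindered enone of rings that have already reacted.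

Step 2
Reactants: 4 (E)-1,2-bis[(6S)-8-oxo-1,4-dioxaspiro[4.5]dec-9-en-6-yl]ethene
Product: 6 (E)-1,2-bis[(6R,7R)-7-methyl-8-oxo-1,4-dioxaspiro[4.5]dec-9-en-6-yl]ethene, via dilithium bis-dienolate 5 (not isolated)
Conditions: LiN(iPr)2 (2.3 equiv), THF, −78 °C (4 added to the base); MeI (6 equiv), −78 → −30 °C
Reagents that add atoms: iodomethane, CI
Why: Kinetic α′-deprotonation–alkylation of a cyclohexenone, one methyl group per ring: C8 and C14 are quaternary, so C10 and C18 are the only acidic carbons and the methyl groups can go nowhere else, while the (E)-alkene keeps each enolate from reaching the enone of the other ring. Iodomethane should approach anti to the neighbouring C9 (C13) substituent (trans product), but this centre is planarised again in step 4 and its configuration is of no consequence.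

Step 3
Reactants: 6 (E)-1,2-bis[(6R,7R)-7-methyl-8-oxo-1,4-dioxaspiro[4.5]dec-9-en-6-yl]ethene
Product: 7 1,2-bis[(6R,7R)-7-methyl-8-oxo-1,4-dioxaspiro[4.5]decan-6-yl]ethane (the C2-symmetric bis(2-methylcyclohexanone) bis-ketal)
Conditions: H2 (1 atm), 5% Pt/C, EtOAc, 23 °C, stopped after 3 equiv H2
Reagents that add atoms: none
Why: Heterogeneous hydrogenation of three disubstituted C=C bonds (two enone, one bridge); platinum is chosen over palladium for its lower tendency to migrate double bonds and to cleave allylic C–O bonds, which protects the allylic stereocentres C9 and C13 and the dioxolanes, and under neutral conditions the ketones are left alone. No new stereocentre is formed.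

Step 4
Reactants: 7 1,2-bis[(6R,7R)-7-methyl-8-oxo-1,4-dioxaspiro[4.5]decan-6-yl]ethane; 8 pent-1-en-3-one (ethyl vinyl ketone: two molecules are incorporated)
Product: 10 tetracyclic bis(4-methyl-4-en-3-one) bis-ketal (9R,10R,13R,18R)-8,8:14,14-bis(ethylenedioxy)-24,26,27,30-tetranoronocera-4,17(22)-diene-3,21-dione, via bis-Michael adduct 9 (not isolated)
Conditions: 8 (3.0 equiv, slow addition), KOH (0.3 equiv), EtOH, −10 → 0 °C; then NaOEt (2.5 equiv), EtOH, 70 °C
Reagents that add atoms: pent-1-en-3-one (second molecule of 8), CCC(=O)C=C
Why: Under equilibrating alkoxide each ketone is converted into its more substituted enolate (C5=C10, C17=C18), and each enolate adds to its own molecule of 8 in Michael fashion, so that two molecules of 8 are taken up and the bis-1,5-diketone 9 results. The closest known reaction type is the Robinson annulation of 2-methyl-3-alkylcyclohexanones with alkyl vinyl ketones. On heating, the ethyl ketone enolates (C4, C22) attack the ring carbonyls C5 and C17 in a 6-(enolexo)-exo-trig aldol closure for ring A and for ring E, and E1cB dehydration (two molecules of water lost) gives the tetrasubstituted C4=C5 and C17=C22 enones, the thermodynamic sink that also drains any reversible bridged aldol. The new stereocentres C10 and C18 are controlled by their neighbours C9 and C13: A(1,2) strain between the enolate methyl and the bridge turns the bridge pseudoaxial, and the stereoelectronically favoured axial attack then occurs anti to it, so that the C1–C10 (C18–C19) bond forms trans to the bridge and the angular methyl ends up cis to it. The axial dioxolane oxygen at C8 (C14) is syn-axial to the incoming enone in either chair-like transition state and therefore should slow the addition without changing its sense. The two rings react independently, each under its own stereocentre, so the matching C9/C13 configurations translate into the C2-symmetric product. The step needs regioselectivity for C10/C18 over the C6/C16 methylenes, which the thermodynamic enolate and the irreversible condensation are meant to secure, and chemoselectivity, which follows from the base stability of the dioxolanes and the non-acidity of C9 and C13 (β to the carbonyls).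

Step 5
Reactants: 10 (9R,10R,13R,18R)-8,8:14,14-bis(ethylenedioxy)-24,26,27,30-tetranoronocera-4,17(22)-diene-3,21-dione
Product: 12 (5R,9R,10S,13R,17R,18S)-8,8:14,14-bis(ethylenedioxy)-26,27-dinoronocerane-3,21-dione (trans-fused bis(4,4-dimethyl-3-ketone) bis-ketal), via dilithium bis-enolate 11 (not isolated)
Conditions: Li (6 equiv), NH3(l)/THF, t-BuOH (2.0 equiv), −78 °C; isoprene; then MeI (10 equiv), −78 → −33 °C
Reagents that add atoms: iodomethane, CI
Why: Reductive alkylation of an enone (dissolving-metal reduction with enolate trapping): two-electron reduction and protonation at C5 (C17) by t-BuOH give the regiodefined C3=C4 (C21=C22) lithium enolates 11, which iodomethane alkylates at C4 (C22) only, one methyl group per ring, completing the gem-dimethyl groups. Protonation of the β-carbanion should occur axially, anti to the angular methyl, so H5 and H17 end up trans to the C10 and C18 methyls (trans-decalins); the dioxolanes are inert to Li/NH3.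

Step 6
Reactants: 12 (5R,9R,10S,13R,17R,18S)-8,8:14,14-bis(ethylenedioxy)-26,27-dinoronocerane-3,21-dione
Product: 14 (3S,5R,9R,10S,13R,17R,18S,21S)-3,21-dihydroxy-26,27-dinoronocerane-8,14-dione, via diol bis-ketal 13 (not isolated)
Conditions: NaBH4 (3 equiv), MeOH/THF, 0 → 23 °C; acetone; then 2 M aq. HCl, THF, 23 °C
Reagents that add atoms: water, O
Why: Hydride reduction followed by acetal hydrolysis in one flask: in 4,4-dimethyl-3-oxo trans-decalins NaBH4 should deliver hydride to the axial face and give the equatorial alcohols (3S, 21S), cis to the angular methyls. After the excess hydride is destroyed with acetone, aqueous acid removes both dioxolanes; C9 and C13, now α to ketones, already carry the thermodynamically preferred equatorial side chain, so equilibration cannot invert them.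

Step 7
Reactants: 14 (3S,5R,9R,10S,13R,17R,18S,21S)-3,21-dihydroxy-26,27-dinoronocerane-8,14-dione
Product: 15 α-onocerin, (3S,5R,9S,10R,13S,17R,18R,21S)-onocera-8(26),14(27)-diene-3,21-diol
Conditions: Ph3PCH3Br (8 equiv), KOtBu (7.5 equiv), toluene, 23 → 90 °C
Reagents that add atoms: methyltriphenylphosphonium bromide, C[P+](c1ccccc1)(c1ccccc1)c1ccccc1.[Br-]
Why: Wittig methylenation; the non-stabilised ylide is used in excess because the two hydroxyl groups are deprotonated, and heating should overcome the hindrance at C8 and C14. No stereocentre is created, and any enolisation toward C9 or C13 returns to the favoured equatorial epimer.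

## Compound list

1 | 1,4-dioxaspiro[4.5]deca-6,9-dien-8-one | O=C1C=CC2(OCCO2)C=C1 | starting material
2 | (E)-1,2-bis(4,4,5,5-tetramethyl-1,3,2-dioxaborolan-2-yl)ethene | CC1(C)OB(/C=C/B2OC(C)(C)C(C)(C)O2)OC1(C)C | starting material
3 | (6S)-6-[(E)-2-(4,4,5,5-tetramethyl-1,3,2-dioxaborolan-2-yl)ethenyl]-1,4-dioxaspiro[4.5]dec-9-en-8-one | O=C1C=CC2(OCCO2)[C@H](/C=C/B3OC(C)(C)C(C)(C)O3)C1 | intermediate (not isolated)
4 | (E)-1,2-bis[(6S)-8-oxo-1,4-dioxaspiro[4.5]dec-9-en-6-yl]ethene | O=C1C=CC2(OCCO2)[C@H](/C=C/[C@@H]3CC(=O)C=CC34OCCO4)C1 | intermediate
5 | dilithium bis-dienolate of 4 (O-lithiated at both ring carbonyls, C10 and C18 deprotonated) | [Li]OC1=C[C@@H](/C=C/[C@@H]3C=C(O[Li])C=CC34OCCO4)C2(OCCO2)C=C1 | intermediate (not isolated)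
6 | (E)-1,2-bis[(6R,7R)-7-methyl-8-oxo-1,4-dioxaspiro[4.5]dec-9-en-6-yl]ethene | O=C1C=CC2(OCCO2)[C@H](/C=C/[C@@H]3[C@@H](C)C(=O)C=CC34OCCO4)[C@H]1C | intermediate
7 | 1,2-bis[(6R,7R)-7-methyl-8-oxo-1,4-dioxaspiro[4.5]decan-6-yl]ethane | O=C1CCC2(OCCO2)[C@H](CC[C@@H]3[C@@H](C)C(=O)CCC34OCCO4)[C@H]1C | intermediate
8 | pent-1-en-3-one (ethyl vinyl ketone) | CCC(=O)C=C | starting material
9 | 1,2-bis[(6R,7R)-7-methyl-8-oxo-7-(3-oxopentyl)-1,4-dioxaspiro[4.5]decan-6-yl]ethane | O=C1CCC2(OCCO2)[C@H](CC[C@@H]3[C@@](C)(CCC(=O)CC)C(=O)CCC34OCCO4)[C@@]1(C)CCC(=O)CC | intermediate (not isolated)
10 | (9R,10R,13R,18R)-8,8:14,14-bis(ethylenedioxy)-24,26,27,30-tetranoronocera-4,17(22)-diene-3,21-dione | CC1=C2CCC3(OCCO3)[C@H](CC[C@@H]4[C@@]5(C)CCC(=O)C(C)=C5CCC46OCCO6)[C@@]2(C)CCC1=O | intermediate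
11 | dilithium 3,21-bis-enolate of the 5,17-dihydro derivative of 10 (C3=C4 and C21=C22 enolates, trans ring fusions) | O1CCOC12CC[C@H]3C(C)=C(O[Li])CC[C@]3(C)[C@H]2CC[C@H]2C4(OCCO4)CC[C@H]4C(C)=C(O[Li])CC[C@]24C | intermediate (not isolated)
12 | (5R,9R,10S,13R,17R,18S)-8,8:14,14-bis(ethylenedioxy)-26,27-dinoronocerane-3,21-dione | O1CCOC12CC[C@H]3C(C)(C)C(=O)CC[C@]3(C)[C@H]2CC[C@H]2C4(OCCO4)CC[C@H]4C(C)(C)C(=O)CC[C@]24C | intermediate
13 | (3S,5R,9R,10S,13R,17R,18S,21S)-8,8:14,14-bis(ethylenedioxy)-26,27-dinoronocerane-3,21-diol | O1CCOC12CC[C@H]3C(C)(C)[C@@H](O)CC[C@]3(C)[C@H]2CC[C@H]2C4(OCCO4)CC[C@H]4C(C)(C)[C@@H](O)CC[C@]24C | intermediate (not isolated)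
14 | (3S,5R,9R,10S,13R,17R,18S,21S)-3,21-dihydroxy-26,27-dinoronocerane-8,14-dione | O=C1CC[C@H]2C(C)(C)[C@@H](O)CC[C@]2(C)[C@H]1CC[C@H]1C(=O)CC[C@H]2C(C)(C)[C@@H](O)CC[C@]12C | intermediate
15 | α-onocerin, (3S,5R,9S,10R,13S,17R,18R,21S)-onocera-8(26),14(27)-diene-3,21-diol | C=C1CC[C@H]2C(C)(C)[C@@H](O)CC[C@]2(C)[C@H]1CC[C@H]1C(=C)CC[C@H]2C(C)(C)[C@@H](O)CC[C@]12C | target

## Step count and least certain steps

Total: 7 steps, all in one line. Longest linear sequence: 7 steps from 1.

Step 4 (key step). The most likely failure is Michael addition through the less hindered C6/C16 enolates, followed by incomplete reaction of one of the two rings, polymerisation of 8, and some loss of facial selectivity because the incoming enone is syn-axial to a dioxolane oxygen. The fallback sets out from 6 and comes back at 10. In 6 the ring unsaturation and the quaternary ketal carbons leave C10 and C18 as the only enolisable positions. Deprotonation with LiN(iPr)2 (THF, −78 °C) and addition of 2-(triethylsilyl)pent-1-en-3-one (one molecule per ring) would give the bis(α-silyl 1,5-diketone) F1, again by attack anti to the bridge. KOH in MeOH would then remove the silyl groups and effect aldol condensation to the bis(4,6-dien-3-one) F2. Hydrogenation with RhCl(PPh3)3 (H2, benzene/EtOH) is expected to saturate only the three disubstituted alkenes (C6=C7, C15=C16, C11=C12) and to leave the tetrasubstituted enones, giving 10.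

Step 1. Likely failures are a second addition to the enone of a ring that has already reacted (oligomers), protodeboronation that stops the sequence at a vinyl-terminated mono-adduct, and insufficient enantioselectivity in one of the two additions (meso isomer). The fallback sets out from 1 and comes back at 4. Rhodium-catalysed asymmetric conjugate addition of CH2=CHBF3K ([RhCl(C2H4)2]2, (S,S)-Ph-bod*, aqueous dioxane) would give (6S)-6-ethenyl-1,4-dioxaspiro[4.5]dec-9-en-8-one F3, whose enantiomeric purity can be checked on a simple compound. Homometathesis of the vinyl groups of two molecules of this compound with second-generation Hoveyda–Grubbs catalyst would then form the C11=C12 bond and give 4.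

Step 3. The risk is double-bond migration on the metal surface before reduction, which would scramble the allylic centres C9 and C13; over-reduction of the ketones is a lesser concern. The fallback sets out from 6 and comes back at 7 without a surface-bound allyl species. Conjugate reduction of both enones with [(Ph3P)CuH]6 (toluene, then aqueous work-up) would give (E)-1,2-bis[(6R,7R)-7-methyl-8-oxo-1,4-dioxaspiro[4.5]decan-6-yl]ethene F4. Diimide (2-nitrobenzenesulfonyl hydrazide, Et3N) would then reduce the bridge alkene by concerted hydrogen transfer to give 7.

Step 5. Likely failures are proton transfer between enolate and product (mono-methyl or over-methylated rings), over-reduction of the carbonyls and incomplete alkylation of one of the two enolates. The fallback sets out from 10 and comes back at 12. Deconjugative α-methylation of the dienolates (KOtBu, MeI, t-BuOH/THF) would give the bis(4,4-dimethyl-5-en-3-one) F5 (C5=C6 and C16=C17). Hydrogenation (H2, PtO2, EtOAc) from the face opposite the angular methyls would then set the trans ring fusions and give 12.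

Step 7. The risk is enolisation of the hindered C8/C14 ketones by the basic ylide, so that one or both carbonyls are recovered instead of olefinated. The fallback sets out from 14 and comes back at 15 by Peterson olefination. Addition of Me3SiCH2Li/CeCl3 (excess, THF, −78 °C), a weakly basic nucleophile, would give the bis(β-hydroxysilane) F6 (configuration at C8 and C14 left open). Elimination with KH in THF would then give 15 without exposing the methylenes to acid.

## Further compounds

F1 | step 4 | (E)-1,2-bis[(6R,7R)-7-methyl-8-oxo-7-(3-oxo-2-triethylsilylpentyl)-1,4-dioxaspiro[4.5]dec-9-en-6-yl]ethene (mixture at the silyl-bearing carbons) | O=C1C=CC2(OCCO2)[C@H](/C=C/[C@@H]3[C@@](C)(CC([Si](CC)(CC)CC)C(=O)CC)C(=O)C=CC34OCCO4)[C@@]1(C)CC([Si](CC)(CC)CC)C(=O)CC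
F2 | step 4 | (9R,10R,13R,18R,11E)-8,8:14,14-bis(ethylenedioxy)-24,26,27,30-tetranoronocera-4,6,11,15,17(22)-pentaene-3,21-dione | CC1=C2C=CC3(OCCO3)[C@H](/C=C/[C@@H]4[C@@]5(C)CCC(=O)C(C)=C5C=CC46OCCO6)[C@@]2(C)CCC1=O
F3 | step 1 | (6S)-6-ethenyl-1,4-dioxaspiro[4.5]dec-9-en-8-one | O=C1C=CC2(OCCO2)[C@H](C=C)C1
F4 | step 3 | (E)-1,2-bis[(6R,7R)-7-methyl-8-oxo-1,4-dioxaspiro[4.5]decan-6-yl]ethene | O=C1CCC2(OCCO2)[C@H](/C=C/[C@@H]3[C@@H](C)C(=O)CCC34OCCO4)[C@H]1C
F5 | step 5 | (9R,10R,13R,18R)-8,8:14,14-bis(ethylenedioxy)-26,27-dinoronocera-5,16-diene-3,21-dione | O1CCOC12CC=C3C(C)(C)C(=O)CC[C@]3(C)[C@H]2CC[C@H]2C4(OCCO4)CC=C4C(C)(C)C(=O)CC[C@]24C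
F6 | step 7 | 8,14-bis(trimethylsilylmethyl)-26,27-dinoronocerane-3,8,14,21-tetraol (C8 and C14 configuration open) | C[Si](C)(C)CC1(O)CC[C@H]2C(C)(C)[C@@H](O)CC[C@]2(C)[C@H]1CC[C@H]1C(O)(C[Si](C)(C)C)CC[C@H]2C(C)(C)[C@@H](O)CC[C@]12C
A1 | alternative 1 | bis(6-ene-8-silyloxy trans-decalin) 11,12-dione | CC(C)(C)[Si](C)(C)O[C@H]1C=C[C@H]2C(C)(C)[C@@H](OCOC)CC[C@]2(C)[C@H]1C(=O)C(=O)[C@H]1[C@@H](O[Si](C)(C)C(C)(C)C)C=C[C@H]2C(C)(C)[C@@H](OCOC)CC[C@]12C
A2 | alternative 1 | open-chain bis-trienyl 1,2-dione | CC(C)(C)[Si](C)(C)O/C=C/C=C/C(C)(C)[C@@H](OCOC)CC/C(C)=C/C(=O)C(=O)/C=C(C)/CC[C@H](OCOC)C(C)(C)/C=C/C=C/O[Si](C)(C)C(C)(C)C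
A3 | alternative 2 | C2-symmetric 2,5-bis(ring A) hex-3-enedioic acid | OC(=O)[C@H](/C=C/[C@@H](C(=O)O)[C@@]1(C)C=C[C@H](O[Si](c2ccccc2)(c2ccccc2)C(C)(C)C)C(C)(C)[C@@H]1CO[Si](C)(C)C(C)(C)C)[C@@]1(C)C=C[C@H](O[Si](c2ccccc2)(c2ccccc2)C(C)(C)C)C(C)(C)[C@@H]1CO[Si](C)(C)C(C)(C)C
A4 | alternative 2 | (E)-hex-3-enedioate diester of two ring A cyclohex-2-enols | O=C(C/C=C/CC(=O)O[C@@H]1C=C(C)[C@@H](CO[Si](C)(C)C(C)(C)C)C(C)(C)[C@H]1O[Si](c2ccccc2)(c2ccccc2)C(C)(C)C)O[C@@H]1C=C(C)[C@@H](CO[Si](C)(C)C(C)(C)C)C(C)(C)[C@H]1O[Si](c2ccccc2)(c2ccccc2)C(C)(C)C
A5 | alternative 3 | 11-oxo-5-en-6-silyloxy coupled product | C=C1CC(O[Si](C)(C)C(C)(C)C)=C2C(C)(C)[C@@H](O[Si](C)(C)C(C)(C)C)CC[C@]2(C)[C@H]1C(=O)C[C@H]1C(=C)CC[C@H]2C(C)(C)[C@@H](O[Si](C)(C)C(C)(C)C)CC[C@]12C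
A6 | alternative 3 | ring A 6-silyloxy diene | C=C(O[Si](C)(C)C(C)(C)C)C1=C(C)CC[C@H](O[Si](C)(C)C(C)(C)C)C1(C)C
A7 | alternative 3 | allenyl ketone carrying the finished D/E half | C=C=CC(=O)C[C@H]1C(=C)CC[C@H]2C(C)(C)[C@@H](O[Si](C)(C)C(C)(C)C)CC[C@]12C
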